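| setting | birch | ash | larch | grey | teal | ochre | green |
|---|---|---|---|---|---|---|---|
| starting material | 0.050 M | 0.050 M | 0.050 M | 0.050 M | 0.050 M | 0.050 M (fed, over 0.750 h) | 0.050 M |
| reagent | 0.055 M | 0.037 M | 0.083 M | 0.0550 M | 0.0550 M | 0.0550 M | 0.0550 M |
| free catalyst | 7.5 mM | 7.5 mM | 7.5 mM | 7.5 mM | 7.5 mM | 7.5 mM | 7.5 mM |
| remark | run made earlier | run made earlier | run made earlier | everything together in a closed stirred flask, run for 1.5 h | a single well-mixed tank run continuously and read at steady state, 1.5 h in it on average | all but starting material at the start; starting material goes in evenly over 0.750 h, the run ends at 1.5 h | a tube with plug flow, the mixed feed as stated, residence time 1.5 h |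
| time |  |  |  | 1.5 h |  | 1.5 h | 1.5 h |

| run | time / min | target / % | isomer of the product / % |
|---|---|---|---|
| birch | 10.0 | 16 | 2 |
| birch | 20.0 | 33 | 14 |
| birch | 30.0 | 40 | 24 |
| birch | 40.0 | 44 | 38 |
| birch | 50.0 | 47 | 53 |
| ash | 5.00 | 7 | 0 |
| ash | 15.0 | 24 | 7 |
| ash | 25.0 | 37 | 18 |
| ash | 40.0 | 36 | 34 |
| ash | 50.0 | 31 | 46 |
| larch | 10.0 | 17 | 4 |
| larch | 20.0 | 32 | 12 |
| larch | 30.0 | 44 | 21 |
| larch | 40.0 | 45 | 37 |
| larch | 50.0 | 47 | 54 |

(standard deviation of a reading: 1.5 percentage points)

- the stated concentrations are those of everything mixed, before any reaction; amounts are the same in each set-up
- on the list of suspects stand: reagent + free catalyst <-> catalyst intermediate A; 2 catalyst intermediate B <-> resting dimer; starting material + catalyst intermediate B <-> catalyst intermediate C; target <-> isomer of the product; catalyst intermediate B -> spent catalyst; catalyst intermediate C -> free catalyst + target; catalyst intermediate A <-> catalyst intermediate B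
- the feed brings no volume worth counting
- the earlier runs were made in a closed, stirred flask

1. the set-up with the highest share of target in all that became target or isomer of the product, at the outlet or at the end ("none" if the first two lie within 2 percentage points) (grey / teal / ochre / green / none)
2. share of target in all that became target or isomer of the product, at the outlet or at the end, grey
3. share of target in all that became target or isomer of the product, at the outlet or at the end, teal
4. share of target in all that became target or isomer of the product, at the outlet or at the end, ochre
5. share of target in all that became target or isomer of the product, at the outlet or at the end, green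

**Reading the amounts.** The amounts of target and isomer of the product in the birch run, which is grey's recipe, climb nearly steadily and add up to 100% by 50.0 min, so you may treat the making as a constant rate r over a window T of that length. Between 30.0 min and 50.0 min the isomer gains 29 percentage points while target reads about 44%, which gives, as a reading, k = 0.0330 min⁻¹, the drain constant, the fraction of target passing to isomer per minute.

**Two extremes.** Integrate dc(target)/dt = r − k·c(target) over T, then let target fall for the remaining time, and the share of target (the selectivity) at time t is (1 − exp(−kT))/(kT) · exp(−k(t − T)). Put the making into one instant at the start of a 1.5 h run and you get 5.13%; stretch it across the whole run and you get 31.9%. A window of 50.0 min, shorter than the run, lies between them at 13.1%, and that is my number for grey and for green, a tube with plug flow being a closed flask read along its length. Ochre's feed brings its charge in 45 min, faster than the birch run's making, so I place ochre near grey's end of that range. For the tank, the steady balance replaces the integral and gives 1/(1 + kτ) = 25.2%, with τ the 1.5 h spent there on average.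

**The forecast.** It names teal as best, with 16% for grey, 28% for teal, 17% for ochre and 16% for green, the grey and teal values standing above my figures, and of ochre it says: “It is almost the same as batch”.

**The result.** The best set-up is teal, with 15.3% for grey, 27.0% for teal, 24.3% for ochre and 15.3% for green.

    reagent + free catalyst ⇌ catalyst intermediate A (K = 170 L mol⁻¹, k = 15.0 L mol⁻¹ s⁻¹)
    2 catalyst intermediate B ⇌ resting dimer, settled at all times (K = 41.0 L mol⁻¹)
    starting material + catalyst intermediate B ⇌ catalyst intermediate C (K = 1400 L mol⁻¹, k = 5.80 L mol⁻¹ s⁻¹)
    target ⇌ isomer of the product (K = 30.0, k = 5.50 × 10⁻⁴ s⁻¹)
    catalyst intermediate B → spent catalyst (k = 0.00100 s⁻¹)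
    catalyst intermediate C → free catalyst + target (k = 0.00370 s⁻¹)
    catalyst intermediate A ⇌ catalyst intermediate B (K = 1.90, k = 0.0130 s⁻¹)

**Where ochre parts.** The main reason for green's low share is the time given: green stands at 15.3% as run and at 3.23% left ten times as long. Ochre stands at 24.3% with the slow dosing and at 15.3% without it, and that dosing is a part of the story, not the whole of it. At the end of the feed, 0.750 h, ochre still holds 31.5% as starting material, with target at 34.3%. The drain constant carries that target down to 7.78% by 1.5 h, against 23.9% found, so by this reckoning about 16 points of the charge stands as target made after the feed stopped. Green read at 40 min, with its making still under way, reckons by the window term at 55.5% and stands at 54.5%.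

The runs are simulated for an exercise, noise included.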